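**Retrosynthetic overview**
1. Target 35 comes from mild hydrolysis of the bridged 1,3-oxazinium salt 34. Salt 34 comes from an intramolecular [4+2] cycloaddition of the N-methylene acyliminium ion of lactam 31 with its own (Z)-pentenyl chain. This step closes the oxazinium ring and the nine-membered ring E together and sets the carbinol and methyl-bearing carbons.
2. Lactam 31 (rings A–D) comes from ring C closure by reductive α-alkylation of the AB enone with a pendant aldehyde. Ring D comes from a lactone-to-lactam acyl transfer.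
3. The AB enone comes from a Robinson annulation (ring B) on a spiro cyclopentanone. That ketone comes from a Michael–Dieckmann annulation (ring A) of dimethyl succinate with the α-methylene lactone 20.
4. Lactone 20 comes from the quaternary γ-lactam 15. Lactam 15 comes from an organocatalytic Michael addition of (Z)-hept-5-enal to β-nitroacrolein dimethyl acetal.
5. Ring order: temporary γ-lactam, temporary γ-lactone, A, B, D, C, then oxazinium ring plus E in one operation, then opening of the oxazinium ring.

Assumption: ring letters are A (cyclopentane with CO2Me), B (cyclohexenone), C (cyclohexene), D (δ-lactam) and E (nine-membered ring). Simple reagents such as Boc2O or Ac2O appear under "Reagents that add atoms" and carry no compound number.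

Step 1
Reactants: 1 tetrahydro-2H-pyran-2-ol; 2 ethyltriphenylphosphonium bromide
Product: 3 (5Z)-hept-5-en-1-ol
Conditions: 2 (2.3 equiv), KN(SiMe3)2 (2.2 equiv), THF, 0 °C; then 1, −78 °C → rt
Reagents that add atoms: none
Why: Wittig olefination of the open hydroxy-aldehyde form of the lactol with the non-stabilised ethylidene ylide goes through the kinetically favoured cis-oxaphosphetane and gives the (Z)-alkene needed later for the syn amino alcohol.

Step 2
Reactants: 3 (5Z)-hept-5-en-1-ol
Product: 4 (5Z)-hept-5-enal
Conditions: TEMPO (5 mol %), PhI(OAc)2, CH2Cl2, rt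
Reagents that add atoms: none
Why: Oxoammonium (TEMPO) oxidation stops at the aldehyde and does not touch or isomerise the (Z)-alkene.

Step 3
Reactants: 5 2,2-dimethoxyacetaldehyde; 6 nitromethane
Product: 8 (E)-3,3-dimethoxy-1-nitroprop-1-ene, via nitroaldol 7 (not isolated)
Conditions: K2CO3 (5 mol %), 0 °C → rt; extract, dry; MeSO2Cl, NEt3 (2.2 equiv), CH2Cl2, −10 °C
Reagents that add atoms: none
Why: Henry (nitroaldol) addition followed by mesylation and E1cB elimination gives the thermodynamically preferred (E)-nitroalkene.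

Step 4
Reactants: 4 (5Z)-hept-5-enal; 8 (E)-3,3-dimethoxy-1-nitroprop-1-ene
Product: 9 (2S,5Z)-2-[(2S)-1,1-dimethoxy-3-nitropropan-2-yl]hept-5-enal
Conditions: (R)-α,α-diphenylprolinol trimethylsilyl ether (10 mol %), 4-nitrophenol (10 mol %), toluene, 0 °C → rt
Reagents that add atoms: none
Why: In this Hayashi–Jørgensen enamine-catalysed Michael addition the (E)-enamine, shielded by the CPh2(OSiMe3) group of the (R)-catalyst, attacks the nitroalkene through the synclinal transition state and fixes the acetal-bearing carbon in the absolute configuration of the target (syn adduct), while the aldehyde α-centre is erased in step 8.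

Step 5
Reactants: 9 nitro aldehyde
Product: 10 (2S,5Z)-2-[(2S)-1,1-dimethoxy-3-nitropropan-2-yl]hept-5-enoic acid
Conditions: NaClO2, NaH2PO4, 2-methylbut-2-ene, t-BuOH–H2O, 0 °C → rt
Reagents that add atoms: sodium chlorite [Na+].[O-]Cl=O
Why: Pinnick oxidation converts the aldehyde into the acid at a buffered pH that the acetal tolerates, and the scavenger alkene protects the (Z)-alkene from HOCl.

Step 6
Reactants: 10 nitro acid
Product: 12 (3S,4S)-4-(dimethoxymethyl)-3-[(3Z)-pent-3-en-1-yl]pyrrolidin-2-one, via amino acid 11 (not isolated)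
Conditions: Zn dust, HCO2NH4, MeOH, rt; filter, concentrate; toluene, 100 °C
Reagents that add atoms: none
Why: Zinc/ammonium formate transfer reduction of the aliphatic nitro group spares the alkene and the acetal, and the γ-amino acid then lactamises thermally (5-exo-trig) without touching the stereocentres.

Step 7
Reactants: 12 γ-lactam
Product: 13 tert-butyl (3S,4S)-4-(dimethoxymethyl)-2-oxo-3-[(3Z)-pent-3-en-1-yl]pyrrolidine-1-carboxylate
Conditions: Boc2O, DMAP (0.1 equiv), MeCN, rt
Reagents that add atoms: di-tert-butyl dicarbonate CC(C)(C)OC(=O)OC(=O)OC(C)(C)C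
Why: N-acylation removes the N–H before enolate chemistry and makes the lactam carbonyl imide-like for the reductive opening in step 9.

Step 8
Reactants: 13 N-Boc lactam; 14 methyl bromoacetate
Product: 15 tert-butyl (3S,4S)-4-(dimethoxymethyl)-3-(2-methoxy-2-oxoethyl)-2-oxo-3-[(3Z)-pent-3-en-1-yl]pyrrolidine-1-carboxylate
Conditions: LiN(SiMe3)2, THF, −78 °C; 14, −78 → −40 °C
Reagents that add atoms: none
Why: In this enolate alkylation the planar lactam enolate takes up the reactive bromoacetate on the ring face anti to the neighbouring dimethoxymethyl group (1,2-induction in a five-membered ring), which sets the first all-carbon quaternary centre.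

Step 9
Reactants: 15 quaternary N-Boc lactam
Product: 17 tert-butyl {(2S)-3,3-dimethoxy-2-[(3S)-5-oxo-3-[(3Z)-pent-3-en-1-yl]oxolan-3-yl]propyl}carbamate, via hydroxy ester 16 (not isolated)
Conditions: NaBH4, MeOH–THF, 0 °C → rt; aq NH4Cl
Reagents that add atoms: none
Why: Borohydride reductive ring opening of the imide-like N-Boc lactam is faster than reduction of the methyl ester, and the neopentyl alkoxide then lactonises onto that ester (5-exo-trig), which turns the lactam carbonyl into the future CH2O carbon with both stereocentres untouched.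

Step 10
Reactants: 17 γ-lactone
Product: 20 tert-butyl {(2S)-3,3-dimethoxy-2-[(3R)-4-methylidene-5-oxo-3-[(3Z)-pent-3-en-1-yl]oxolan-3-yl]propyl}carbamate, via Mannich base 18 (not isolated), via trimethylammonium iodide 19 (not isolated)
Conditions: LiN(i-Pr)2 (2.2 equiv), THF, −78 °C; CH2=NMe2+ I−, −78 °C → rt; MeI, CH2Cl2, rt; aq NaHCO3, rt
Reagents that add atoms: N,N-dimethylmethyleneiminium iodide (Eschenmoser's salt) C=[N+](C)C.[I-]
Why: Eschenmoser methylenation (Mannich reaction of the lactone enolate, N-methylation, E1cB elimination) installs the one-carbon acceptor, and the descriptor at the quaternary carbon changes only through CIP ranking.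

Step 11
Reactants: 20 α-methylene lactone; 21 dimethyl succinate
Product: 23 methyl (4R,5S)-4-[(2S)-1-(tert-butoxycarbonylamino)-3,3-dimethoxypropan-2-yl]-1,6-dioxo-4-[(3Z)-pent-3-en-1-yl]-2-oxaspiro[4.4]nonane-8-carboxylate (C-8 epimers), via Michael adduct 22 (not isolated)
Conditions: 21 (3 equiv), LiN(i-Pr)2 (3 equiv), THF, −78 °C; 20; −78 → −30 °C; AcOH quench at −30 °C
Reagents that add atoms: none
Why: In this tandem Michael addition–Dieckmann condensation the succinate enolate adds to the exocyclic methylene, and the lactone enolate so formed is acylated intramolecularly (5-exo-trig) on the face opposite the bulky branched amino-acetal substituent, which closes ring A and sets the second quaternary centre next to the first.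

Step 12
Reactants: 23 spiro keto lactone; 24 but-3-en-2-one
Product: 26 AB enone spiro-fused to the γ-lactone (ester carbon R; ring-fusion CH epimers), via oxobutyl ketone 25 (not isolated)
Conditions: 24 (1.5 equiv), KOt-Bu (0.3 equiv), t-BuOH–THF, 0 °C → rt; then pyrrolidine (0.5 equiv), AcOH (0.8 equiv), toluene, 70 °C
Reagents that add atoms: none
Why: In this Robinson annulation the only enolisable α-carbon adds to the enone, KOt-Bu/t-BuOH equilibrates both epimerisable ring A carbons so that the larger oxobutyl chain takes the face of the flat lactone carbonyl and the smaller CO2Me lies trans to it on the face of the quaternary carbon (the target configuration), and the amine-catalysed aldol condensation onto the hindered ketone then closes ring B.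

Step 13
Reactants: 26 AB enone lactone
Product: 29 acetoxymethyl δ-lactam (rings A B D; dimethyl acetal retained), via ammonium chloride 27 (not isolated), via hydroxy lactam 28 (not isolated)
Conditions: HCl (dioxane)–MeOH, 0 °C → rt; evaporate; NEt3, MeOH, 55 °C; evaporate; Ac2O, pyridine, DMAP (cat.), CH2Cl2, 0 °C
Reagents that add atoms: acetic anhydride CC(=O)OC(C)=O
Why: Acidolysis of the Boc group in methanol keeps the dimethyl acetal, the freed amine opens the γ-lactone by O-to-N acyl transfer (6-exo-trig aminolysis) to close ring D, and the released neopentyl alcohol is acetylated while the lactam N–H stays free.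

Step 14
Reactants: 29 acetal lactam
Product: 31 tetracyclic lactam (rings A–D) bearing CH2OAc and the (Z)-pent-3-enyl chain, via aldehyde 30 (not isolated)
Conditions: CF3CO2H–H2O–CH2Cl2, 0 °C; evaporate; pyrrolidine (1.5 equiv), AcOH (1.5 equiv), diethyl 2,6-dimethyl-1,4-dihydropyridine-3,5-dicarboxylate (1.3 equiv), EtOH, 60 °C; then aq NaOAc–AcOH, rt
Reagents that add atoms: none
Why: Proposed new method: pyrrolidine converts the enone into its heteroannular dienamine, whose α-carbon adds to the aldehyde, loss of water gives a cross-conjugated iminium ion that the Hantzsch ester reduces at the exocyclic carbon, and hydrolysis returns the tetrasubstituted enone (an intramolecular extension of organocatalytic reductive alkylation of Hagemann-type esters and of Stork dienamine α-alkylation), the formyl-bearing carbon correcting itself through enamine epimerisation because only the isomer cis to ring A can close the bicyclo[3.3.1] system, and the ring-fusion C–H being set by kinetic γ-protonation of the dienamine anti to the neighbouring CO2Me.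

Step 15
Reactants: 31 tetracyclic lactam
Product: 34 bridged 5,6-dihydro-4H-1,3-oxazinium trifluoromethanesulfonate (six rings), via N-chloromethyl lactam 32 (not isolated), via N-acyliminium triflate 33 (not isolated)
Conditions: (CH2O)n, Me3SiCl, CHCl3, 45 °C; evaporate; AgOSO2CF3, 2,6-di-tert-butylpyridine, CH2Cl2 (0.002 M), −40 °C → rt; filter
Reagents that add atoms: paraformaldehyde (as formaldehyde) C=O; silver trifluoromethanesulfonate [Ag+].[O-]S(=O)(=O)C(F)(F)F
Why: Proposed new method: ionisation gives an N-acyliminium ion whose O=C–N+=CH2 unit is locked s-cis by ring D and acts as a 4π heterodiene toward the tethered alkene (intramolecular version of the known polar [4+2] amidoalkylation cycloaddition of N-acyliminium ions with alkenes to 1,3-oxazinium salts), the two-carbon tether from the quaternary carbon allows only the inner alkene carbon to reach the carbonyl oxygen and only on the lactam face that carries the chain, and suprafacial addition to the (Z)-alkene therefore sets the carbinol and methyl-bearing carbons as (R,R) (syn) while the oxazinium ring and ring E close in the same operation.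

Step 16
Reactants: 34 oxazinium triflate
Product: 35 target CNP0123592.1
Conditions: aq NaHCO3, THF, 0 °C → rt
Reagents that add atoms: water O
Why: In this iminium ether hydrolysis hydroxide adds to the C=N+ carbon and the tetrahedral intermediate expels the alkoxide rather than the amine, which gives the lactam and the free secondary alcohol with the carbinol C–O bond intact (retention), under conditions too mild to cleave the acetate or methyl ester or to epimerise the ester and ring-fusion carbons.

**Compound list**
1 | tetrahydro-2H-pyran-2-ol | OC1CCCCO1 | starting material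
2 | ethyltriphenylphosphonium bromide | CC[P+](c1ccccc1)(c1ccccc1)c1ccccc1.[Br-] | starting material
3 | (5Z)-hept-5-en-1-ol | C/C=C\CCCCO | intermediate
4 | (5Z)-hept-5-enal | C/C=C\CCCC=O | intermediate
5 | 2,2-dimethoxyacetaldehyde | COC(OC)C=O | starting material
6 | nitromethane | C[N+](=O)[O-] | starting material
7 | 1,1-dimethoxy-3-nitropropan-2-ol (racemic, not isolated) | COC(OC)C(O)C[N+](=O)[O-] | intermediate
8 | (E)-3,3-dimethoxy-1-nitroprop-1-ene | COC(OC)/C=C/[N+](=O)[O-] | intermediate
9 | (2S,5Z)-2-[(2S)-1,1-dimethoxy-3-nitropropan-2-yl]hept-5-enal | O=C[C@@H](CC/C=C\C)[C@@H](C[N+](=O)[O-])C(OC)OC | intermediate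
10 | (2S,5Z)-2-[(2S)-1,1-dimethoxy-3-nitropropan-2-yl]hept-5-enoic acid | OC(=O)[C@@H](CC/C=C\C)[C@@H](C[N+](=O)[O-])C(OC)OC | intermediate
11 | (2S,5Z)-2-[(2S)-3-amino-1,1-dimethoxypropan-2-yl]hept-5-enoic acid (not isolated) | OC(=O)[C@@H](CC/C=C\C)[C@@H](CN)C(OC)OC | intermediate
12 | (3S,4S)-4-(dimethoxymethyl)-3-[(3Z)-pent-3-en-1-yl]pyrrolidin-2-one | O=C1NC[C@@H](C(OC)OC)[C@@H]1CC/C=C\C | intermediate
13 | tert-butyl (3S,4S)-4-(dimethoxymethyl)-2-oxo-3-[(3Z)-pent-3-en-1-yl]pyrrolidine-1-carboxylate | O=C1N(C(=O)OC(C)(C)C)C[C@@H](C(OC)OC)[C@@H]1CC/C=C\C | intermediate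
14 | methyl bromoacetate | COC(=O)CBr | starting material
15 | tert-butyl (3S,4S)-4-(dimethoxymethyl)-3-(2-methoxy-2-oxoethyl)-2-oxo-3-[(3Z)-pent-3-en-1-yl]pyrrolidine-1-carboxylate | O=C1N(C(=O)OC(C)(C)C)C[C@@H](C(OC)OC)[C@@]1(CC(=O)OC)CC/C=C\C | intermediate
16 | methyl (3S,6Z)-3-[(2S)-1-(tert-butoxycarbonylamino)-3,3-dimethoxypropan-2-yl]-3-(hydroxymethyl)oct-6-enoate (not isolated) | COC(=O)C[C@](CC/C=C\C)(CO)[C@@H](CNC(=O)OC(C)(C)C)C(OC)OC | intermediate
17 | tert-butyl {(2S)-3,3-dimethoxy-2-[(3S)-5-oxo-3-[(3Z)-pent-3-en-1-yl]oxolan-3-yl]propyl}carbamate | O=C1C[C@](CC/C=C\C)(CO1)[C@@H](CNC(=O)OC(C)(C)C)C(OC)OC | intermediate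
18 | α-(dimethylaminomethyl) derivative of lactone 17 (α-epimers, not isolated) | O=C1OC[C@](CC/C=C\C)([C@@H](CNC(=O)OC(C)(C)C)C(OC)OC)C1CN(C)C | intermediate
19 | trimethylammonium iodide of 18 (not isolated) | O=C1OC[C@](CC/C=C\C)([C@@H](CNC(=O)OC(C)(C)C)C(OC)OC)C1C[N+](C)(C)C.[I-] | intermediate
20 | tert-butyl {(2S)-3,3-dimethoxy-2-[(3R)-4-methylidene-5-oxo-3-[(3Z)-pent-3-en-1-yl]oxolan-3-yl]propyl}carbamate | C=C1C(=O)OC[C@]1(CC/C=C\C)[C@@H](CNC(=O)OC(C)(C)C)C(OC)OC | intermediate
21 | dimethyl succinate | COC(=O)CCC(=O)OC | starting material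
22 | Michael adduct of 21 and 20, drawn in neutral form (present as its lactone enolate, not isolated) | COC(=O)CC(CC1C(=O)OC[C@]1(CC/C=C\C)[C@@H](CNC(=O)OC(C)(C)C)C(OC)OC)C(=O)OC | intermediate
23 | methyl (4R,5S)-4-[(2S)-1-(tert-butoxycarbonylamino)-3,3-dimethoxypropan-2-yl]-1,6-dioxo-4-[(3Z)-pent-3-en-1-yl]-2-oxaspiro[4.4]nonane-8-carboxylate (C-8 epimers) | COC(=O)C1C[C@@]2(C(=O)OC[C@]2(CC/C=C\C)[C@@H](CNC(=O)OC(C)(C)C)C(OC)OC)C(=O)C1 | intermediate
24 | but-3-en-2-one (methyl vinyl ketone) | C=CC(C)=O | starting material
25 | (8R)-7-(3-oxobutyl) derivative of 23 (not isolated) | COC(=O)[C@@H]1C[C@@]2(C(=O)OC[C@]2(CC/C=C\C)[C@@H](CNC(=O)OC(C)(C)C)C(OC)OC)C(=O)C1CCC(C)=O | intermediate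
26 | AB enone (hydrindenone) spiro-fused at the allylic ring A carbon to the γ-lactone; ester carbon R; ring-fusion CH epimers | COC(=O)[C@@H]1C[C@@]2(C(=O)OC[C@]2(CC/C=C\C)[C@@H](CNC(=O)OC(C)(C)C)C(OC)OC)C3=CC(=O)CCC13 | intermediate
27 | ammonium chloride from 26 after loss of Boc (not isolated) | COC(=O)[C@@H]1C[C@@]2(C(=O)OC[C@]2(CC/C=C\C)[C@@H](C[NH3+])C(OC)OC)C3=CC(=O)CCC13.[Cl-] | intermediate
28 | hydroxymethyl δ-lactam, rings A, B, D (not isolated) | COC(=O)[C@@H]1C[C@@]2(C(=O)NC[C@@H](C(OC)OC)[C@]2(CO)CC/C=C\C)C3=CC(=O)CCC13 | intermediate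
29 | acetoxymethyl δ-lactam, rings A, B, D, dimethyl acetal | COC(=O)[C@@H]1C[C@@]2(C(=O)NC[C@@H](C(OC)OC)[C@]2(COC(C)=O)CC/C=C\C)C3=CC(=O)CCC13 | intermediate
30 | aldehyde from 29 (not isolated) | COC(=O)[C@@H]1C[C@@]2(C(=O)NC[C@@H](C=O)[C@]2(COC(C)=O)CC/C=C\C)C3=CC(=O)CCC13 | intermediate
31 | tetracyclic N–H lactam, rings A–D, with CH2OAc and (Z)-pent-3-enyl on the quaternary bridge carbon | COC(=O)[C@@H]1C[C@@]23C(=O)NC[C@@H](CC5=C2[C@@H]1CCC5=O)[C@]3(COC(C)=O)CC/C=C\C | intermediate
32 | N-chloromethyl derivative of 31 (not isolated) | COC(=O)[C@@H]1C[C@@]23C(=O)N(CCl)C[C@@H](CC5=C2[C@@H]1CCC5=O)[C@]3(COC(C)=O)CC/C=C\C | intermediate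
33 | N-methylene acyliminium triflate of 31 (not isolated) | COC(=O)[C@@H]1C[C@@]23C(=O)[N+](=C)C[C@@H](CC5=C2[C@@H]1CCC5=O)[C@]3(COC(C)=O)CC/C=C\C.[O-]S(=O)(=O)C(F)(F)F | intermediate
34 | bridged hexacyclic 5,6-dihydro-4H-1,3-oxazinium triflate | COC(=O)[C@@H]1C[C@@]23C6=[N+]4C[C@@H](CC5=C2[C@@H]1CCC5=O)[C@]3(COC(C)=O)CC[C@@H](O6)[C@H](C)C4.[O-]S(=O)(=O)C(F)(F)F | intermediate
35 | CNP0123592.1 (ester carbon R, lactam α-carbon R, lactam β′-CH S, ring-fusion CH R, acetoxymethyl carbon R, carbinol R, methyl carbon R) | COC(=O)[C@@H]1C[C@@]23C(=O)N4C[C@@H](CC5=C2[C@@H]1CCC5=O)[C@]3(COC(C)=O)CC[C@@H](O)[C@H](C)C4 | target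

**Totals**
Total step count: 16.
Longest linear sequence: 15 (steps 1, 2 and 4–16).

**Three steps most likely to fail, each with one fallback**

Step 11 (Michael–Dieckmann annulation).
- The risks are a reversed Dieckmann closure, retro-Claisen opening, and no control at the ester carbon.
- The fallback sets out from 17 and comes back at 23, this time as the single (8R) ester epimer.
- Methyl acrylate and methyl glyoxylate are joined with DABCO (Morita–Baylis–Hillman reaction) to dimethyl 2-hydroxy-3-methylidenebutanedioate F1.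
- Acetylation of that alcohol gives dimethyl 2-acetoxy-3-methylidenebutanedioate F2.
- The lithium enolate of 17 displaces the acetate in the SN2′ sense to give the fumarate-type lactone triester F3.
- This triester has no enolisable carbon between its two ester groups, so further LiN(SiMe3)2 can cyclise it only through the lactone enolate. The product is the spiro cyclopentenone ester F4, which is stabilised as its extended enolate.
- Conjugate reduction with [(Ph3P)CuH]6 then delivers hydrogen to the flat ring from the face away from the quaternary carbon and gives 23.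

Step 14 (reductive ring C closure).
- The risks are slow dienamine formation and reductive amination of the aldehyde.
- The fallback sets out from 30, which is now isolated, and comes back at 31.
- The aldehyde is reduced selectively with NaBH(OAc)3 to the primary alcohol F5.
- An Appel reaction (I2, PPh3, imidazole) converts it into the primary iodide F6.
- Ring C is then closed by a classical Stork alkylation of the preformed pyrrolidine dienamine (MeCN, 80 °C) followed by buffered hydrolysis. This replaces the redox-neutral condensation–hydride sequence by an SN2 displacement.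

Step 15 (bridging [4+2] cycloaddition).
- The risks are allylic strain of the (Z)-alkene in the transition state, oligomerisation, and proton loss from the cation.
- The fallback sets out from 31 and comes back at 35.
- Selective ozonolysis of the isolated alkene (O3, then Me2S; the tetrasubstituted enone is inert) gives the chain aldehyde F7.
- Reagent-controlled (Z)-crotylboration, using the Ipc2B enantiomer that gives the (R)-carbinol, gives the syn homoallylic alcohol F8.
- A second ozonolysis gives the β-hydroxy aldehyde F9, which closes reversibly onto the lactam N–H to the cyclic N-acyl hemiaminal F10.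
- Reduction with Et3SiH and BF3·OEt2 then gives 35. In this variant the two chain stereocentres come from the reagent and ring E is closed by reductive N-alkylation.

**Further compounds**
F1 | step 11 | dimethyl 2-hydroxy-3-methylidenebutanedioate (racemic) | COC(=O)C(O)C(=C)C(=O)OC
F2 | step 11 | dimethyl 2-acetoxy-3-methylidenebutanedioate (racemic) | COC(=O)C(OC(C)=O)C(=C)C(=O)OC
F3 | step 11 | fumarate-type lactone triester (lactone α-epimers) | COC(=O)/C=C(\CC1C(=O)OC[C@]1(CC/C=C\C)[C@@H](CNC(=O)OC(C)(C)C)C(OC)OC)C(=O)OC
F4 | step 11 | spiro cyclopentenone ester | COC(=O)C1=CC(=O)[C@@]2(C1)C(=O)OC[C@]2(CC/C=C\C)[C@@H](CNC(=O)OC(C)(C)C)C(OC)OC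
F5 | step 14 | primary alcohol from 30 | COC(=O)[C@@H]1C[C@@]2(C(=O)NC[C@@H](CO)[C@]2(COC(C)=O)CC/C=C\C)C3=CC(=O)CCC13
F6 | step 14 | primary iodide | COC(=O)[C@@H]1C[C@@]2(C(=O)NC[C@@H](CI)[C@]2(COC(C)=O)CC/C=C\C)C3=CC(=O)CCC13
F7 | step 15 | chain aldehyde | COC(=O)[C@@H]1C[C@@]23C(=O)NC[C@@H](CC5=C2[C@@H]1CCC5=O)[C@]3(COC(C)=O)CCC=O
F8 | step 15 | syn homoallylic alcohol | COC(=O)[C@@H]1C[C@@]23C(=O)NC[C@@H](CC5=C2[C@@H]1CCC5=O)[C@]3(COC(C)=O)CC[C@@H](O)[C@H](C)C=C
F9 | step 15 | β-hydroxy aldehyde | COC(=O)[C@@H]1C[C@@]23C(=O)NC[C@@H](CC5=C2[C@@H]1CCC5=O)[C@]3(COC(C)=O)CC[C@@H](O)[C@H](C)C=O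
F10 | step 15 | cyclic N-acyl hemiaminal (hemiaminal epimers) | COC(=O)[C@@H]1C[C@@]23C(=O)N4C[C@@H](CC5=C2[C@@H]1CCC5=O)[C@]3(COC(C)=O)CC[C@@H](O)[C@H](C)C4O
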